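Count turnovers.

common to all: Q 8.00 × 10⁻⁴ M

|  | E | J | time |
|---|---|---|---|
| north-west | 0.400 M |  |  |
| south-west | 1.20 M |  |  |
| south | 0.400 M | 0.200 M |  |
| south-east | 2.00 M |  | 19 min |

| run | time / min | [J] / M |
|---|---|---|
| north-west run | 0.76 | 0.034 |
| north-west run | 1.4 | 0.060 |
| north-west run | 2.8 | 0.111 |
| north-west run | 5.2 | 0.175 |
| north-west run | 10 | 0.260 |
| north-west run | 19 | 0.305 |
| south-west run | 0.76 | 0.051 |
| south-west run | 1.4 | 0.075 |
| south-west run | 2.8 | 0.136 |
| south-west run | 5.2 | 0.220 |
| south-west run | 10 | 0.304 |
| south-west run | 19 | 0.370 |
| south run | 0.76 | 0.232 |
| south run | 1.4 | 0.270 |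
| south run | 2.8 | 0.307 |
| south run | 5.2 | 0.375 |
| south run | 10 | 0.457 |
| south run | 19 | 0.518 |

(standard deviation of a reading: 0.006 M)

- Overall: E -> J, with Q as catalyst.
- Constant volume, constant temperature.
- What is held in complexes is read along with the free species.
- An order is taken over about fifteen percent of the charge, up and down.

- order of the initial rate in [E], near the charge of the north-west run, the rate being that where two percent of its E are J (one fixed amount of J, the same in the runs compared)
- J in the south-east run at 19 min, as a share of the E charged

**Fading slope.** In the south-west run, J gains 0.0292 min⁻¹ of the charge per minute between 2.8 min and 5.2 min. Between 10 min and 19 min it gains 0.00611 min⁻¹. Yet 69.2% of the E charged is still not J at the last reading. The fall is therefore read as loss of Q, at 0.149 min⁻¹. The north-west run, with a third of the E, reads 0.159 min⁻¹, so this reckoning carries the south-west pace to the south-east flask.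

**Turnover budget.** The south-west slope, fading at that pace, adds a tail to the last reading, and the curve levels at 32.9% of the south-west charge. That level gives 494 J per Q charged: the turnover budget, the J one Q makes before it is lost, usually called the turnover number.

**South-east curve.** The same budget and the same Q charge put the level at 19.8% of the larger E charge. The curve starts with a slope of 0.0295 min⁻¹ of the charge per minute. Its knee comes at 6.71 min, where J is 12.5% of the charge. At 19 min it stands at 18.6%.

**Early order.** Chords to 2.8 min give an order of 0.185 between the north-west and south-west charges. This is a value across that span, not the local order.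

**Forecast.** The forecast gives an order of 0.25 and a share of 19.5%, a higher share than this reckoning, on the ground “saturation is slightly higher than in the south-west run”.

**Result.** The simulation gives an order of 0.27 and a share of 18.5%.

    Q + E ⇌ QE, settled at all times (12.80 M⁻¹)
    QE → J + Q (116.4 min⁻¹)
    2 E ⇌ E2, settled at all times (20.20 M⁻¹)
    Q + E → Rx + E (3.096 M⁻¹ min⁻¹)

**The count.** In the south-east run, J at 19 min amounts to 463 turnovers per Q, which is 93.7% of the budget of 494. The reaction of Q + E to Rx + E is the main reason for so low a share. The simulated south-east run without that step reaches 60.5% of the E charged, which is 1510 turnovers per Q, or 3.06 budgets.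

The runs are simulated on assumed constants, noise included.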